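**Strategy**

Everything rests on the bond between furan C2 (the ring carbon between O1 and the methyl-bearing C3) and C13 of the tridecanoic acid chain. C13 is read as the former α-carbon of a C14 α,ω-diacid: the N-acyloxyphthalimide of monomethyl tetradecanedioate is a latent 12-(methoxycarbonyl)dodecyl radical. The other precursor, 4-methyl-2-pentylfuran, carries its only free α-C–H exactly at the future C2 and is zincated there. A nickel-catalysed decarboxylative Negishi coupling expels CO2 and joins both halves in one operation, giving the whole C23 skeleton as its methyl ester; saponification ends the route. The target has no stereocentre.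

Key step: step 4

Remark: the target has no stereocentre and no stereogenic double bond, so the structure drawn is a single achiral compound and no stereocontrol is needed. Monomethyl tetradecanedioate is taken as a purchasable half ester of the commercial C14 diacid.

**Route**

Step 1
Reactants: 1 hept-1-yne; 2 chloroacetone (1-chloropropan-2-one)
Product: 5 2-(hept-1-yn-1-yl)-2-methyloxirane (racemic), via lithium hept-1-yn-1-ide 3 (not isolated), via lithium 1-chloro-2-methylnon-3-yn-2-olate 4 (not isolated)
Conditions: n-BuLi, THF, −78 °C; then 2, −78 °C; then DMPU, −78 °C → rt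
Reagents that add atoms: none
Why: Low-temperature 1,2-addition of the lithium acetylide to the activated carbonyl of the α-chloroketone should outrun enolisation, and the chlorohydrin alkoxide should close to the epoxide by intramolecular Williamson substitution on warming (Darzens-type halohydrin closure); the quaternary centre forms as a racemate and is erased in step 2.

Step 2
Reactants: 5 2-(hept-1-yn-1-yl)-2-methyloxirane
Product: 6 4-methyl-2-pentylfuran
Conditions: AuCl3 (5 mol%), MeCN, rt
Reagents that add atoms: none
Why: Gold(III)-catalysed cycloisomerisation of an alkynyl epoxide: the epoxide oxygen attacks the activated distal alkyne carbon, the tertiary propargylic C–O bond breaks, and proton loss with protodeauration should give the aromatic furan, whose 2,4-dialkyl pattern is fixed by the connectivity of 5.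

Step 3
Reactants: 7 14-methoxy-14-oxotetradecanoic acid (monomethyl tetradecanedioate)
Product: 8 1-(1,3-dioxoisoindolin-2-yl) 14-methyl tetradecanedioate
Conditions: N-hydroxyphthalimide, DIC, DMAP (10 mol%), CH2Cl2, rt
Reagents that add atoms: N-hydroxyphthalimide, O=C1c2ccccc2C(=O)N1O
Why: Steglich-type carbodiimide esterification of the free carboxyl group should give the redox-active ester, the methyl ester end being inert.

Step 4
Reactants: 6 4-methyl-2-pentylfuran (2.5 equiv); 8 1-(1,3-dioxoisoindolin-2-yl) 14-methyl tetradecanedioate (limiting)
Product: 11 methyl 13-(3-methyl-5-pentylfuran-2-yl)tridecanoate, via (3-methyl-5-pentylfuran-2-yl)lithium 9 (not isolated), via (3-methyl-5-pentylfuran-2-yl)zinc chloride 10 (not isolated)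
Conditions: n-BuLi, THF, 0 °C → rt; ZnCl2, THF, 0 °C → rt; then 8, NiCl2·glyme (20 mol%), 4,4′-di-tert-butyl-2,2′-bipyridine (40 mol%), THF/DMF, rt
Reagents that add atoms: none
Why: n-BuLi removes the only ring α-proton of 6 (C5–H, between O1 and the methyl-bearing C4; the β C3–H and the side-chain C–H bonds are far less acidic), and ZnCl2 turns furyllithium 9 into the ester-tolerant furylzinc chloride 10. Transmetalation of 10 to nickel gives a furyl–Ni(I) species that reduces the N-acyloxyphthalimide 8 by single-electron transfer; N–O cleavage and loss of CO2 release the primary 12-(methoxycarbonyl)dodecyl radical, which is captured at nickel, and reductive elimination from furyl(alkyl)Ni(III) forms the furan C2–C13 bond. The closest known reaction type is the nickel-catalysed decarboxylative Negishi arylation of redox-active esters with (hetero)arylzinc halides. No ring is closed and no stereocentre is created. The step needs site selectivity on the furan, which the pre-formed C–Zn bond fixes, and chemoselectivity for the activated ester over the methyl ester, which follows because only the N-acyloxyphthalimide accepts an electron and organozinc reagents do not add to esters at room temperature. Unreacted zinc reagent returns 6 on work-up and can be recovered.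

Step 5
Reactants: 11 methyl 13-(3-methyl-5-pentylfuran-2-yl)tridecanoate
Product: 12 13-(3-methyl-5-pentylfuran-2-yl)tridecanoic acid
Conditions: LiOH·H2O, THF/MeOH/H2O, rt, under argon; then 1 M HCl to pH 3–4, 0 °C
Reagents that add atoms: lithium hydroxide, [Li+].[OH-]
Why: Saponification (BAc2) of the unhindered methyl ester under mild base should leave the acid- and oxidation-sensitive trialkylfuran intact, the acidification being kept cold and brief.

**Compound list**

1 | hept-1-yne | CCCCCC#C | starting material
2 | chloroacetone (1-chloropropan-2-one) | CC(=O)CCl | starting material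
3 | lithium hept-1-yn-1-ide | CCCCCC#C[Li] | intermediate
4 | lithium 1-chloro-2-methylnon-3-yn-2-olate (racemic) | CCCCCC#CC(C)([O-])CCl.[Li+] | intermediate
5 | 2-(hept-1-yn-1-yl)-2-methyloxirane (racemic) | CCCCCC#CC1(C)CO1 | intermediate
6 | 4-methyl-2-pentylfuran | CCCCCc1cc(C)co1 | intermediate
7 | 14-methoxy-14-oxotetradecanoic acid | COC(=O)CCCCCCCCCCCCC(=O)O | starting material
8 | 1-(1,3-dioxoisoindolin-2-yl) 14-methyl tetradecanedioate | COC(=O)CCCCCCCCCCCCC(=O)ON1C(=O)c2ccccc2C1=O | intermediate
9 | (3-methyl-5-pentylfuran-2-yl)lithium | CCCCCc1cc(C)c([Li])o1 | intermediate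
10 | (3-methyl-5-pentylfuran-2-yl)zinc chloride | CCCCCc1cc(C)c([Zn]Cl)o1 | intermediate
11 | methyl 13-(3-methyl-5-pentylfuran-2-yl)tridecanoate | CCCCCc1cc(C)c(CCCCCCCCCCCCC(=O)OC)o1 | intermediate
12 | 13-(3-methyl-5-pentylfuran-2-yl)tridecanoic acid (achiral) | CCCCCc1cc(C)c(CCCCCCCCCCCCC(=O)O)o1 | target

**Count**

Total steps: 5. Longest linear sequence: 4 steps (1, 2, 4, 5).

**Steps most likely to fail**

Step 4. Capture of the primary alkyl radical by the ortho-substituted furyl–nickel species may be slow, so that radical reduction or dimerisation, homocoupling of the furylzinc and protodezincation take over. The fallback sets out from 6 and uses polar acylation followed by deoxygenation. 13-Methoxy-13-oxotridecanoic acid (monomethyl brassylate, COC(=O)CCCCCCCCCCCC(=O)O) is converted with oxalyl chloride and catalytic DMF in CH2Cl2 into methyl 13-chloro-13-oxotridecanoate F1. Friedel–Crafts acylation of 6 at its only free α-position (SnCl4, CH2Cl2, −78 → −20 °C) should give methyl 13-(3-methyl-5-pentylfuran-2-yl)-13-oxotridecanoate F2. Huang–Minlon Wolff–Kishner reduction (N2H4·H2O, KOH, diethylene glycol, 130 → 195 °C, then cold dilute HCl) should pass through the hydrazone 13-hydrazinylidene-13-(3-methyl-5-pentylfuran-2-yl)tridecanoic acid F3, saponify the ester in the same flask and come back to the route at the target 12.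

Step 2. The Lewis-acidic gold salt may trigger Meinwald rearrangement or oligomerisation of the tertiary propargylic epoxide faster than cyclisation, and the volatile product may be lost on isolation. The fallback sets out from 5. Basic hydrolysis (KOH, DMSO/H2O, 90 °C) should open the epoxide to 2-methylnon-3-yne-1,2-diol F4. Silver(I)-catalysed 5-endo-dig hydroalkoxylation (AgNO3 10 mol% on silica gel, CH2Cl2, rt) should give 3-methyl-5-pentyl-2,3-dihydrofuran-3-ol F5, which is expected to lose water on the support and return to the route at 6.

Step 1. The basic acetylide may enolise chloroacetone instead of adding to it, and the lithium alkoxide may close to the epoxide incompletely. The fallback sets out from 1. Sonogashira coupling with 2-bromopropene (Pd(PPh3)2Cl2, CuI, Et3N, rt) should give 2-methylnon-1-en-3-yne F6. Prilezhaev epoxidation (mCPBA, NaHCO3, CH2Cl2, 0 °C), selective for the alkene over the alkyne, should return to the route at 5.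

**Further compounds**

F1 | step 4 | methyl 13-chloro-13-oxotridecanoate | COC(=O)CCCCCCCCCCCC(=O)Cl
F2 | step 4 | methyl 13-(3-methyl-5-pentylfuran-2-yl)-13-oxotridecanoate | CCCCCc1cc(C)c(C(=O)CCCCCCCCCCCC(=O)OC)o1
F3 | step 4 | 13-hydrazinylidene-13-(3-methyl-5-pentylfuran-2-yl)tridecanoic acid | CCCCCc1cc(C)c(C(=NN)CCCCCCCCCCCC(=O)O)o1
F4 | step 2 | 2-methylnon-3-yne-1,2-diol (racemic) | CCCCCC#CC(C)(O)CO
F5 | step 2 | 3-methyl-5-pentyl-2,3-dihydrofuran-3-ol (racemic) | CCCCCC1=CC(C)(O)CO1
F6 | step 1 | 2-methylnon-1-en-3-yne | CCCCCC#CC(C)=C
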